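**Strategy.** The tetrahydrofuran ring of the furo[2,3-b]chromene ketal (O1, C2, C3, C3a, C9a) is read as a homologated cyclopropyl methyl ketone: C2, C3 and C3a are the three ring carbons of (1R,2R)-1-acetyl-2-methylcyclopropane and C9a–O1 is its acetyl C=O. Disconnection of C3a–C4 and C9a–O9 then leaves the o-quinone methide of 5-(hydroxymethyl)lasiodiplodin. In the key step magnesium iodide opens the cyclopropane, the iodo enolate adds to the quinone methide, and hemiketalisation and O-alkylation close the chroman and tetrahydrofuran rings, a three-to-five ring expansion that sets C3a and C9a from the cyclopropane-derived C3. The macrolide comes from methyl orsellinate by Mitsunobu esterification, ring-closing metathesis and ortho-formylation.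

Key step: step 12

Remark: the ketal is numbered as a furo[2,3-b]chromene (O1, C2, C3, C3a, C4, O9, C9a) and the arene as a benzoate (C1 carries the lactone carbonyl, C2 OMe, C4 O, C5 CH2, C6 the chain); the three starting materials and all reagents are taken as commercial.

Step 1
Reactants: 1 (S)-2-methyloxirane; 2 but-3-en-1-ylmagnesium bromide
Product: 3 (S)-hept-6-en-2-ol
Conditions: CuI (10 mol %), THF, −30 → 0 °C; aq. NH4Cl
Reagents that add atoms: none
Why: Copper-catalysed SN2 opening of the epoxide at its CH2 terminus by the Grignard reagent leaves the stereocenter untouched, so the (S) configuration of 1 is carried into 3.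

Step 2
Reactants: 4 methyl 2,4-dihydroxy-6-methylbenzoate (methyl orsellinate)
Product: 6 methyl 4-(benzyloxy)-2-methoxy-6-methylbenzoate, via monobenzyl ether 5 (not isolated)
Conditions: BnBr (1.0 equiv), K2CO3, DMF, rt; then MeI (3 equiv), 60 °C
Reagents that add atoms: benzyl bromide, BrCc1ccccc1; iodomethane, CI
Why: Williamson etherification in two stages: the 2-OH is hydrogen-bonded to the ester carbonyl and reacts only on heating, so benzyl bromide at room temperature should take the 4-OH and iodomethane at 60 °C then caps the 2-OH.

Step 3
Reactants: 6 methyl 4-(benzyloxy)-2-methoxy-6-methylbenzoate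
Product: 7 4-(benzyloxy)-2-methoxy-6-methylbenzoic acid
Conditions: KOH, DMSO/H2O, 90 °C; then aq. HCl
Reagents that add atoms: potassium hydroxide, [K+].[OH-]
Why: Saponification of the hindered 2,6-disubstituted benzoate needs hot hydroxide in aqueous DMSO, conditions that the benzyl and methyl ethers survive.

Step 4
Reactants: 7 4-(benzyloxy)-2-methoxy-6-methylbenzoic acid; 3 (S)-hept-6-en-2-ol
Product: 8 (R)-hept-6-en-2-yl 4-(benzyloxy)-2-methoxy-6-methylbenzoate
Conditions: PPh3, DIAD, THF, 0 °C → rt
Reagents that add atoms: none
Why: Mitsunobu esterification, in which the hindered carboxylate is the nucleophile in an SN2 displacement on the alkoxyphosphonium ion of 3, so the (S) carbinol becomes the (R) ester.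

Step 5
Reactants: 8 (R)-hept-6-en-2-yl 4-(benzyloxy)-2-methoxy-6-methylbenzoate
Product: 9 (R)-hept-6-en-2-yl 4-(benzyloxy)-2-(but-3-en-1-yl)-6-methoxybenzoate
Conditions: LDA (1.2 equiv), THF, −78 °C; allyl bromide, −78 → −40 °C
Reagents that add atoms: allyl bromide, C=CCBr
Why: Lateral (benzylic) lithiation of the ortho-toluate followed by SN2 alkylation with allyl bromide; the hindered secondary ester should resist self-condensation at −78 °C.

Step 6
Reactants: 9 (R)-hept-6-en-2-yl 4-(benzyloxy)-2-(but-3-en-1-yl)-6-methoxybenzoate
Product: 10 O-benzyl-didehydrolasiodiplodin (12-membered (R)-lactone with a ring CH=CH three carbons from the arene, E/Z mixture)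
Conditions: Grubbs II (5 mol %), CH2Cl2 (1 mM), 40 °C
Reagents that add atoms: none
Why: Ring-closing metathesis of the two terminal alkenes at high dilution closes the 12-membered lactone; the alkene geometry is irrelevant because the double bond is hydrogenated in the next step.

Step 7
Reactants: 10 O-benzyl-didehydrolasiodiplodin
Product: 11 (R)-lasiodiplodin (2-OMe, 4-OH)
Conditions: H2 (1 atm), Pd/C, EtOAc, rt
Reagents that add atoms: none
Why: Heterogeneous hydrogenation should saturate the ring alkene and hydrogenolyse the benzyl ether in one operation, leaving the aryl lactone and the methyl ether intact.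

Step 8
Reactants: 11 (R)-lasiodiplodin
Product: 12 5-formyllasiodiplodin (CHO on the arene carbon between C4–OH and the chain-bearing C6)
Conditions: MgCl2, Et3N, (CH2O)n, MeCN, reflux; aq. HCl
Reagents that add atoms: paraformaldehyde (as formaldehyde), C=O
Why: Magnesium-mediated ortho-formylation (Casnati–Skattebøl): the magnesium phenoxide delivers formaldehyde to an ortho carbon, and of the two the one para to the 2-methoxy group (C5) is not flanked by two oxygens and should react, as in the formylation of 3-methoxyphenol.

Step 9
Reactants: 12 5-formyllasiodiplodin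
Product: 13 5-(hydroxymethyl)lasiodiplodin (salicyl alcohol)
Conditions: NaBH4, THF/MeOH, 0 °C
Reagents that add atoms: none
Why: Chemoselective borohydride reduction of the aldehyde; the hindered aryl lactone should be inert to NaBH4 at 0 °C.

Step 10
Reactants: 1 (S)-2-methyloxirane
Product: 15 (1R,2R)-2-methylcyclopropane-1-carboxylic acid, via ethyl ester 14 (not isolated)
Conditions: (EtO)2P(O)CH2CO2Et, NaH, toluene, 110 °C (sealed vessel); then NaOH, H2O/EtOH, 80 °C; aq. HCl
Reagents that add atoms: triethyl phosphonoacetate, CCOC(=O)CP(=O)(OCC)OCC; sodium hydroxide, [Na+].[OH-]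
Why: Wadsworth–Emmons cyclopropanation: the phosphonate anion opens the epoxide at CH2, the alkoxide takes over the phosphoryl group and the ester enolate displaces the secondary phosphate with inversion, which should give the trans (1R,2R) ester and, after saponification in the same flask, the acid.

Step 11
Reactants: 15 (1R,2R)-2-methylcyclopropane-1-carboxylic acid
Product: 16 1-[(1R,2R)-2-methylcyclopropyl]ethan-1-one
Conditions: MeLi (2.2 equiv), Et2O, 0 °C → rt; then H2O
Reagents that add atoms: methyllithium, [Li]C
Why: Addition of methyllithium to the lithium carboxylate gives a geminal dialkoxide that collapses to the methyl ketone only on aqueous work-up, so over-addition is limited and neither ring stereocenter is touched.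

Step 12
Reactants: 13 5-(hydroxymethyl)lasiodiplodin; 16 1-[(1R,2R)-2-methylcyclopropyl]ethan-1-one
Product: 20 lasiodiplactone A, via o-quinone methide 17 (not isolated), via magnesium iodoenolate 18 (not isolated), via iodo keto phenol 19 (not isolated)
Conditions: MgI2 (1.5 equiv), 16 (3 equiv), 4 Å MS, THF, 70 °C, sealed tube
Reagents that add atoms: none
Why: Proposed new method: iodide, delivered by MgI2 to the Mg-chelated ketone 16, should open the cyclopropane by SN2 attack at its unsubstituted CH2 to give the γ-iodo enolate 18, while the same Lewis acid ionises the salicyl alcohol 13 to o-quinone methide 17; Michael addition of the enolate carbon (the former ring carbon C1 of 16) to the exocyclic CH2 of 17 gives 19, the phenoxide adds to the ketone and the hemiketal oxygen displaces iodide, so that the three cyclopropane carbons and the acetyl C=O become the tetrahydrofuran ring (C2, C3, C3a, C9a, O1), a quinone-methide-interrupted Cloke–Wilson ring expansion. The closest known reaction types are the metal-iodide-promoted ring expansion of cyclopropyl ketones with imines to pyrrolidines (iodide opening, enolate C–C bond formation, ring closure by displacement of iodide), the Cloke–Wilson rearrangement, and the hetero-Diels–Alder reaction of o-quinone methides with 2,4-dimethyl-4,5-dihydrofuran, onto which the sequence converges if the iodo ketone closes to the dihydrofuran first. The chroman ring closes 6-exo-trig (phenoxide O9 onto the C9a carbonyl) and the tetrahydrofuran ring 5-exo-tet (hemiketal O1 onto C2–I). C3 is the untouched methyl-bearing stereocenter of 16; the 5/6 ketal can only be cis-fused, and C3a, epimerisable as the α-carbon of ketone 19, should close with its C4 bond trans to the C3 methyl (methyl on the convex face), the same sense that cycloaddition anti to the methyl would give, which fixes C3a and C9a as (S,S). The step needs iodide attack at CH2 and not at CH(CH3), which SN2 sterics under mildly Lewis acidic, base-free conditions should secure, and C–C bond formation at the ring-derived enolate carbon and not at the acetyl methyl, secured because the enolate is formed regiospecifically by ring opening and not by deprotonation.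

**Compound list**

1 | (S)-2-methyloxirane ((S)-propylene oxide) | C[C@H]1CO1 | starting material
2 | but-3-en-1-ylmagnesium bromide | C=CCC[Mg]Br | starting material
3 | (S)-hept-6-en-2-ol | C[C@H](O)CCCC=C | intermediate
4 | methyl 2,4-dihydroxy-6-methylbenzoate (methyl orsellinate) | COC(=O)c1c(C)cc(O)cc1O | starting material
5 | methyl 4-(benzyloxy)-2-hydroxy-6-methylbenzoate (monobenzyl ether) | COC(=O)c1c(C)cc(OCc2ccccc2)cc1O | intermediate
6 | methyl 4-(benzyloxy)-2-methoxy-6-methylbenzoate | COC(=O)c1c(C)cc(OCc2ccccc2)cc1OC | intermediate
7 | 4-(benzyloxy)-2-methoxy-6-methylbenzoic acid | OC(=O)c1c(C)cc(OCc2ccccc2)cc1OC | intermediate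
8 | (R)-hept-6-en-2-yl 4-(benzyloxy)-2-methoxy-6-methylbenzoate | C=CCCC[C@@H](C)OC(=O)c1c(C)cc(OCc2ccccc2)cc1OC | intermediate
9 | (R)-hept-6-en-2-yl 4-(benzyloxy)-2-(but-3-en-1-yl)-6-methoxybenzoate | C=CCCC[C@@H](C)OC(=O)c1c(CCC=C)cc(OCc2ccccc2)cc1OC | intermediate
10 | O-benzyl-didehydrolasiodiplodin (E/Z mixture) | C[C@@H]1CCCC=CCCc2cc(OCc3ccccc3)cc(OC)c2C(=O)O1 | intermediate
11 | (R)-lasiodiplodin | C[C@@H]1CCCCCCCc2cc(O)cc(OC)c2C(=O)O1 | intermediate
12 | 5-formyllasiodiplodin | C[C@@H]1CCCCCCCc2c(C=O)c(O)cc(OC)c2C(=O)O1 | intermediate
13 | 5-(hydroxymethyl)lasiodiplodin | C[C@@H]1CCCCCCCc2c(CO)c(O)cc(OC)c2C(=O)O1 | intermediate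
14 | ethyl (1R,2R)-2-methylcyclopropane-1-carboxylate | CCOC(=O)[C@@H]1C[C@H]1C | intermediate
15 | (1R,2R)-2-methylcyclopropane-1-carboxylic acid | OC(=O)[C@@H]1C[C@H]1C | intermediate
16 | 1-[(1R,2R)-2-methylcyclopropyl]ethan-1-one | CC(=O)[C@@H]1C[C@H]1C | intermediate
17 | o-quinone methide of 13 (C4 carbonyl, C5 exocyclic methylene) | C[C@@H]1CCCCCCCC2=C(C(=O)O1)C(OC)=CC(=O)C2=C | intermediate
18 | iodomagnesium (S)-5-iodo-4-methylpent-2-en-2-olate (magnesium iodoenolate) | CC(O[Mg]I)=C[C@H](C)CI | intermediate
19 | iodo keto phenol: 5-[2-acetyl-(3S)-4-iodo-3-methylbutyl]lasiodiplodin (epimers at the acetyl-bearing carbon) | C[C@@H]1CCCCCCCc2c(CC(C(C)=O)[C@H](C)CI)c(O)cc(OC)c2C(=O)O1 | intermediate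
20 | lasiodiplactone A | COc1cc2c(c3c1C(=O)O[C@H](C)CCCCCCC3)C[C@H]1[C@H](C)CO[C@@]1(C)O2 | target

**Step count.** Total: 12 steps. Longest linear sequence: 9 steps (steps 2–9 and 12, from methyl orsellinate 4).

**Steps most likely to fail**

1. Step 12 (key step). Iodide may open the ring at the methyl-bearing carbon, or a secondary iodide may undergo halide exchange, which would cost regio- and stereochemical integrity at C3. Proton transfer from the phenol to the iodo enolate may be followed by alkylation at the acetyl methyl. The quinone methide may oligomerise faster than it is captured, and the Lewis acid may cleave the methyl ether next to the lactone carbonyl. The fallback uses known chemistry, sets out from 13 and comes back at 20. Commercial (S)-4-methyldihydrofuran-2(3H)-one is treated with MeLi (1 equiv, Et2O, −78 °C) to give (4S)-2,4-dimethyltetrahydrofuran-2-ol F1, which is dehydrated (cat. TsOH, distillation) to (3S)-3,5-dimethyl-2,3-dihydrofuran F2. Heating 13 with excess F2 (toluene, 160 °C, sealed tube) should generate the o-quinone methide by loss of water and give 20 by inverse-electron-demand hetero-Diels–Alder addition anti to the ring methyl.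

2. Step 8. Formylation may occur at the other ortho carbon (C3, between the two oxygens), a second formyl group may be introduced, or the ester-deactivated phenoxide may convert slowly. The fallback sets out from 10 and comes back at 12. Chemoselective hydrogenation of the ring alkene (H2, RhCl(PPh3)3, benzene) should give O-benzyllasiodiplodin F3. Rieche formylation of this diether (Cl2CHOMe, TiCl4, CH2Cl2, −78 → 0 °C) should go para to the 2-methoxy group and avoid the carbon flanked by two alkoxy groups, giving 5-formyl-O-benzyllasiodiplodin F4. BCl3 (CH2Cl2, −78 °C) then cleaves the benzyl ether next to the aldehyde to give 12.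

3. Step 6. Intermolecular metathesis may give oligomers in competition with closure of the 12-membered ring, and ruthenium hydride-induced alkene migration may lead to ring-contracted lactones. The fallback moves the ring closure from the C=C bond to the ester C–O bond, sets out from 6 and comes back at 10. Lateral lithiation and allylation of 6 (LDA, THF, −78 °C; allyl bromide) gives methyl 4-(benzyloxy)-2-(but-3-en-1-yl)-6-methoxybenzoate F5. Cross-metathesis with 3 (Grubbs II, CH2Cl2, 40 °C) gives the hydroxy alkene methyl ester F6, and saponification (KOH, aq. DMSO, 90 °C) gives the seco acid F7. Mitsunobu macrolactonisation (PPh3, DIAD, toluene, high dilution) with inversion at the (S) carbinol should give 10.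

**Further compounds**

F1 | step 12 | (4S)-2,4-dimethyltetrahydrofuran-2-ol | CC1(O)C[C@H](C)CO1
F2 | step 12 | (3S)-3,5-dimethyl-2,3-dihydrofuran ((S)-2,4-dimethyl-4,5-dihydrofuran) | CC1=C[C@H](C)CO1
F3 | step 8 | O-benzyllasiodiplodin | C[C@@H]1CCCCCCCc2cc(OCc3ccccc3)cc(OC)c2C(=O)O1
F4 | step 8 | 5-formyl-O-benzyllasiodiplodin | C[C@@H]1CCCCCCCc2c(C=O)c(OCc3ccccc3)cc(OC)c2C(=O)O1
F5 | step 6 | methyl 4-(benzyloxy)-2-(but-3-en-1-yl)-6-methoxybenzoate | COC(=O)c1c(CCC=C)cc(OCc2ccccc2)cc1OC
F6 | step 6 | methyl 4-(benzyloxy)-2-[(8S)-8-hydroxynon-3-en-1-yl]-6-methoxybenzoate (E/Z mixture) | COC(=O)c1c(CCC=CCCC[C@H](C)O)cc(OCc2ccccc2)cc1OC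
F7 | step 6 | 4-(benzyloxy)-2-[(8S)-8-hydroxynon-3-en-1-yl]-6-methoxybenzoic acid (seco acid) | OC(=O)c1c(CCC=CCCC[C@H](C)O)cc(OCc2ccccc2)cc1OC
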